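## Retrosynthetic overview

1. Target 18 ⇐ bis-silyl ether 17 by removal of two triisopropylsilyl (TIPS) groups.
2. 17 ⇐ dienyl ether 15 by one intramolecular [2+2] photocycloaddition that makes cyclobutane bonds Ca–Cb and Cc–Cd (Ca = CH on C11 of the oxepine; Cb = CH shared by cyclobutane, cyclopentane and pyran; Cc = CH next to CH2; Cd = CMe2). The enabling feature is that the cyclobutane is a vinylcyclobutane: Ca sits on C11 of the C10=C11 enol ether double bond and Cb sits on the quaternary carbon bearing the pyran oxygen, so cutting these two bonds leaves an aryl-conjugated 10-alkoxy-11-isobutenyl diene and a cyclopentene held four atoms apart by that oxygen.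
3. 15 ⇐ Wittig (adds CMe2) ⇐ alkoxy enal 14 ⇐ vinylic substitution of chloro enal 10 by the alkoxide of (R)-1-methylcyclopent-2-en-1-ol 12, made from (R)-linalool 11 by ring-closing metathesis (the only source of chirality).
4. 10 ⇐ ketone 8 (Vilsmeier chloroformylation) ⇐ dibenzoxepinone 4 (demethylation, bromination, Stille prenylation, silylation) ⇐ acid 1 + phenol 2 (Ullmann ether synthesis, Friedel–Crafts acylation).
5. Ring order: diaryl ether (rings A and B) → oxepinone ring → cyclopentene (separate branch) → dihydropyran and cyclobutane together in the key step.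

Key step: step 11

Assumption: commercial (R)-(−)-linalool of high enantiomeric purity is used; no later step makes or breaks a bond at its carbinol carbon, so its configuration and ee carry through to 18.

## Route

Step 1
Reactants: 1 2-(2-bromo-4-methoxyphenyl)acetic acid; 2 3-methoxyphenol
Product: 3 2-[4-methoxy-2-(3-methoxyphenoxy)phenyl]acetic acid
Conditions: CuI (10 mol %), N,N-dimethylglycine (30 mol %), Cs2CO3, 1,4-dioxane, 100 °C; then aq HCl
Reagents that add atoms: none
Why: Copper-catalysed Ullmann diaryl ether synthesis is standard for 2-halophenylacetic acids, the acid being carried as its cesium carboxylate; no stereocentre is formed.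

Step 2
Reactants: 3 2-[4-methoxy-2-(3-methoxyphenoxy)phenyl]acetic acid
Product: 4 3,7-dimethoxydibenzo[b,f]oxepin-10(11H)-one
Conditions: polyphosphoric acid, 100 °C
Reagents that add atoms: none
Why: Intramolecular Friedel–Crafts acylation should close the seven-membered ketone at the ring-B carbon para to methoxy and ortho to the ether oxygen, the only activated position within reach that is not flanked by two oxygens.

Step 3
Reactants: 4 3,7-dimethoxydibenzo[b,f]oxepin-10(11H)-one
Product: 5 3,7-dihydroxydibenzo[b,f]oxepin-10(11H)-one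
Conditions: BBr3, CH2Cl2, −78 °C → rt; then H2O
Reagents that add atoms: none
Why: Lewis-acid demethylation (boron complexation, then bromide SN2 at methyl) frees both phenols before the acid-sensitive prenyl group is present.

Step 4
Reactants: 5 3,7-dihydroxydibenzo[b,f]oxepin-10(11H)-one
Product: 6 2-bromo-3,7-dihydroxydibenzo[b,f]oxepin-10(11H)-one
Conditions: NBS (1.0 equiv), i-Pr2NH (10 mol %), CH2Cl2, −40 → 0 °C
Reagents that add atoms: N-bromosuccinimide, O=C1CCC(=O)N1Br
Why: Electrophilic aromatic bromination should occur on ring A (a free alkylresorcinol-type phenol, far more nucleophilic than the acyl-deactivated ring B) at C2, which is ortho to OH and para to the ether oxygen, whereas C4 is flanked by two oxygens.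

Step 5
Reactants: 6 2-bromo-3,7-dihydroxydibenzo[b,f]oxepin-10(11H)-one
Product: 7 3,7-dihydroxy-2-(3-methylbut-2-en-1-yl)dibenzo[b,f]oxepin-10(11H)-one
Conditions: tributyl(prenyl)stannane, Pd(PPh3)4 (5 mol %), DMF, 90 °C
Reagents that add atoms: tributyl(3-methylbut-2-en-1-yl)stannane, CCCC[Sn](CCCC)(CCCC)CC=C(C)C
Why: Stille coupling with phosphine-ligated zerovalent palladium should give the linear prenyl arene and tolerates free phenols and the enolisable ketone.

Step 6
Reactants: 7 3,7-dihydroxy-2-(3-methylbut-2-en-1-yl)dibenzo[b,f]oxepin-10(11H)-one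
Product: 8 2-(3-methylbut-2-en-1-yl)-3,7-bis(triisopropylsilyloxy)dibenzo[b,f]oxepin-10(11H)-one
Conditions: TIPSCl, imidazole, DMAP (cat.), DMF, 40 °C
Reagents that add atoms: chlorotri(propan-2-yl)silane, CC(C)[Si](Cl)(C(C)C)C(C)C
Why: Phenol silylation; TIPS aryl ethers are chosen because they should survive Vilsmeier conditions, a tertiary alkoxide, an ylide and light, and leave with fluoride at the end.

Step 7
Reactants: 8 2-(3-methylbut-2-en-1-yl)-3,7-bis(triisopropylsilyloxy)dibenzo[b,f]oxepin-10(11H)-one
Product: 10 10-chloro-2-(3-methylbut-2-en-1-yl)-3,7-bis(triisopropylsilyloxy)dibenzo[b,f]oxepine-11-carbaldehyde, via iminium chloride 9 (not isolated)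
Conditions: POCl3, DMF, CH2Cl2, 0 → 40 °C; then ice-water
Reagents that add atoms: N,N-dimethylformamide, CN(C)C=O; phosphoryl chloride, O=P(Cl)(Cl)Cl; water, O
Why: Vilsmeier–Haack–Arnold chloroformylation of an aryl benzyl ketone: the enol is C-formylated at C11, the C10 oxygen is exchanged for chloride, and the β-chlorovinyl iminium salt is hydrolysed; the ring fixes the alkene geometry.

Step 8
Reactants: 11 (R)-linalool, (3R)-3,7-dimethylocta-1,6-dien-3-ol
Product: 12 (1R)-1-methylcyclopent-2-en-1-ol
Conditions: second-generation Grubbs catalyst RuCl2(=CHPh)(PCy3)(H2IMes) (0.5 mol %), CH2Cl2, 40 °C; distilled from K2CO3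
Reagents that add atoms: none
Why: Ring-closing metathesis between the vinyl group and the trisubstituted alkene extrudes isobutene and forms the cyclopentene without touching the carbinol carbon, so the (R) configuration is retained.

Step 9
Reactants: 10 10-chloro-2-(3-methylbut-2-en-1-yl)-3,7-bis(triisopropylsilyloxy)dibenzo[b,f]oxepine-11-carbaldehyde; 12 (1R)-1-methylcyclopent-2-en-1-ol
Product: 14 10-{[(1R)-1-methylcyclopent-2-en-1-yl]oxy}-2-(3-methylbut-2-en-1-yl)-3,7-bis(triisopropylsilyloxy)dibenzo[b,f]oxepine-11-carbaldehyde, via sodium alkoxide 13 (not isolated)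
Conditions: 12, NaH, THF, 0 °C; then 10, 0 °C → rt
Reagents that add atoms: none
Why: Nucleophilic vinylic substitution (addition–elimination) of the tertiary alkoxide at the formyl-activated β-carbon of the chloro enal; the C–O bond at the stereocentre is untouched, so (R) is retained.

Step 10
Reactants: 14 10-{[(1R)-1-methylcyclopent-2-en-1-yl]oxy}-2-(3-methylbut-2-en-1-yl)-3,7-bis(triisopropylsilyloxy)dibenzo[b,f]oxepine-11-carbaldehyde
Product: 15 10-{[(1R)-1-methylcyclopent-2-en-1-yl]oxy}-11-(2-methylprop-1-en-1-yl)-2-(3-methylbut-2-en-1-yl)-3,7-bis(triisopropylsilyloxy)dibenzo[b,f]oxepine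
Conditions: i-PrPPh3I, n-BuLi, THF, 0 °C; then 14, −78 → 0 °C; product kept cold and dark
Reagents that add atoms: isopropyltriphenylphosphonium iodide, CC(C)[P+](c1ccccc1)(c1ccccc1)c1ccccc1.[I-]
Why: Wittig olefination of the vinylogous formate with the non-stabilised isopropylidene ylide; the new alkene carries two identical methyl groups, so there is no E/Z issue.

Step 11
Reactants: 15 10-{[(1R)-1-methylcyclopent-2-en-1-yl]oxy}-11-(2-methylprop-1-en-1-yl)-2-(3-methylbut-2-en-1-yl)-3,7-bis(triisopropylsilyloxy)dibenzo[b,f]oxepine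
Product: 17 bis(triisopropylsilyl) ether of 18 (hexacyclic adduct; all three aliphatic ring fusions cis), via triplet 1,4-diradical 16 (not isolated)
Conditions: [Ir(dF(CF3)ppy)2(dtbbpy)]PF6 (2 mol %), degassed MeCN (0.01 M), 450 nm LEDs, rt
Reagents that add atoms: none
Why: Triplet energy transfer from the excited iridium complex to the aryl-conjugated 1-alkoxy-1,3-diene (C10=C11–CH=CMe2) gives a triplet that relaxes by twisting about the exocyclic CH=CMe2 bond; its CH terminus adds to the nearer cyclopentene carbon, and the triplet 1,4-diradical 16 (tertiary CMe2 radical and secondary cyclopentyl radical) closes after intersystem crossing. The closest known reaction type is the visible-light, triplet-sensitized intramolecular [2+2] photocycloaddition of 1,3-dienes and styrenes with tethered unactivated alkenes to vinylcyclobutanes. The dihydropyran closes by 6-exo-trig radical addition across the four-atom tether (C11, C10, O, quaternary C), and the cyclobutane closes by 1,4-diradical recombination. The (R) quaternary carbon, the only stereocentre of 15, holds the ether oxygen on one face of the cyclopentene, so the diene reaches only that face (sets Cb); the cyclobutane must then be cis-fused to the five-membered ring (sets Cc) and the six-membered ring cis-fused to the cyclobutane (sets Ca), while Cd is not stereogenic so bond rotation in the triplet costs nothing. The step needs reaction at the isobutenyl C=C rather than the tetrasubstituted ring C10=C11 and straight rather than crossed regiochemistry; bonding at C11 would create two adjacent quaternary carbons in a bicyclo[2.1.1]hexane, and the tether length favours the six-membered ring. The prenyl and cyclopentene alkenes lie far above the sensitizer in triplet energy and should not be excited on their own.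

Step 12
Reactants: 17 bis(triisopropylsilyl) ether of 18
Product: 18 target CNP0185814.1
Conditions: TBAF, AcOH, THF, 0 °C
Reagents that add atoms: none
Why: Fluoride cleavage of both aryl silyl ethers under acetic acid buffering; these near-neutral conditions should spare the enol ether, the prenyl group and the cyclobutane, and no stereocentre is touched.

## Compound list

1 | 2-(2-bromo-4-methoxyphenyl)acetic acid | COc1ccc(CC(=O)O)c(Br)c1 | starting material
2 | 3-methoxyphenol | COc1cccc(O)c1 | starting material
3 | 2-[4-methoxy-2-(3-methoxyphenoxy)phenyl]acetic acid | COc1cccc(Oc2cc(OC)ccc2CC(=O)O)c1 | intermediate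
4 | 3,7-dimethoxydibenzo[b,f]oxepin-10(11H)-one | COc1ccc2CC(=O)c3ccc(OC)cc3Oc2c1 | intermediate
5 | 3,7-dihydroxydibenzo[b,f]oxepin-10(11H)-one | Oc1ccc2CC(=O)c3ccc(O)cc3Oc2c1 | intermediate
6 | 2-bromo-3,7-dihydroxydibenzo[b,f]oxepin-10(11H)-one | Oc1cc2Oc3cc(O)ccc3C(=O)Cc2cc1Br | intermediate
7 | 3,7-dihydroxy-2-(3-methylbut-2-en-1-yl)dibenzo[b,f]oxepin-10(11H)-one | CC(C)=CCc1cc2CC(=O)c3ccc(O)cc3Oc2cc1O | intermediate
8 | 2-(3-methylbut-2-en-1-yl)-3,7-bis(triisopropylsilyloxy)dibenzo[b,f]oxepin-10(11H)-one | CC(C)=CCc1cc2CC(=O)c3ccc(O[Si](C(C)C)(C(C)C)C(C)C)cc3Oc2cc1O[Si](C(C)C)(C(C)C)C(C)C | intermediate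
9 | N-{[10-chloro-2-(3-methylbut-2-en-1-yl)-3,7-bis(triisopropylsilyloxy)dibenzo[b,f]oxepin-11-yl]methylidene}-N-methylmethanaminium chloride (iminium chloride) | CC(C)=CCc1cc2c(cc1O[Si](C(C)C)(C(C)C)C(C)C)Oc1cc(O[Si](C(C)C)(C(C)C)C(C)C)ccc1C(Cl)=C2C=[N+](C)C.[Cl-] | intermediate (not isolated)
10 | 10-chloro-2-(3-methylbut-2-en-1-yl)-3,7-bis(triisopropylsilyloxy)dibenzo[b,f]oxepine-11-carbaldehyde | CC(C)=CCc1cc2c(cc1O[Si](C(C)C)(C(C)C)C(C)C)Oc1cc(O[Si](C(C)C)(C(C)C)C(C)C)ccc1C(Cl)=C2C=O | intermediate
11 | (R)-linalool, (3R)-3,7-dimethylocta-1,6-dien-3-ol | C=C[C@](C)(O)CCC=C(C)C | starting material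
12 | (1R)-1-methylcyclopent-2-en-1-ol | C[C@]1(O)C=CCC1 | intermediate
13 | sodium (1R)-1-methylcyclopent-2-en-1-olate (sodium alkoxide) | C[C@]1([O-])C=CCC1.[Na+] | intermediate (not isolated)
14 | 10-{[(1R)-1-methylcyclopent-2-en-1-yl]oxy}-2-(3-methylbut-2-en-1-yl)-3,7-bis(triisopropylsilyloxy)dibenzo[b,f]oxepine-11-carbaldehyde | CC(C)=CCc1cc2c(cc1O[Si](C(C)C)(C(C)C)C(C)C)Oc1cc(O[Si](C(C)C)(C(C)C)C(C)C)ccc1C(O[C@@]1(C)C=CCC1)=C2C=O | intermediate
15 | 10-{[(1R)-1-methylcyclopent-2-en-1-yl]oxy}-11-(2-methylprop-1-en-1-yl)-2-(3-methylbut-2-en-1-yl)-3,7-bis(triisopropylsilyloxy)dibenzo[b,f]oxepine | CC(C)=CCc1cc2c(cc1O[Si](C(C)C)(C(C)C)C(C)C)Oc1cc(O[Si](C(C)C)(C(C)C)C(C)C)ccc1C(O[C@@]1(C)C=CCC1)=C2C=C(C)C | intermediate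
16 | triplet 1,4-diradical: dihydropyran closed, radicals at the CMe2 carbon and at the cyclopentane CH | CC(C)=CCc1cc2c(cc1O[Si](C(C)C)(C(C)C)C(C)C)Oc1cc(O[Si](C(C)C)(C(C)C)C(C)C)ccc1C1=C2[C@@H]([C](C)C)[C@H]3[CH]CC[C@@]3(C)O1 | intermediate (not isolated)
17 | bis(triisopropylsilyl) ether of the target; cyclobutane CH on C11 (R), central CH (R), CH next to CH2 (S), O-bearing quaternary carbon (R); all ring fusions cis | CC(C)=CCc1cc2c(cc1O[Si](C(C)C)(C(C)C)C(C)C)Oc1cc(O[Si](C(C)C)(C(C)C)C(C)C)ccc1C1=C2[C@@H]2[C@H]3[C@H](CC[C@@]3(C)O1)C2(C)C | intermediate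
18 | CNP0185814.1; same configuration as 17, both phenols free | CC(C)=CCc1cc2c(cc1O)Oc1cc(O)ccc1C1=C2[C@@H]2[C@H]3[C@H](CC[C@@]3(C)O1)C2(C)C | target

## Step count and risks

Total steps: 12. Longest linear sequence: 11 (steps 1–7 and 9–12); the linalool branch contributes step 8.

Steps most likely to fail:

**Step 11 (key photocycloaddition).** The first C–C bond must come from the delocalised, stabilised terminus of the diene triplet adding to an unactivated cyclopentene, so unproductive triplet decay may outrun cyclisation. Hydrogen transfer within the 1,4-diradical, crossed addition at the ring double bond, or slow thermal [3,3] rearrangement of the allyl vinyl ether during long irradiation may also divert material. The fallback sets out from ketone 8 and returns at 17. Amine-catalysed condensation of 8 with citral (ethylenediammonium diacetate, toluene, 80 °C) should give dienone F1, which closes in the same flask by oxa-6π electrocyclisation to racemic 2H-pyran F2. Preparative chiral-phase HPLC separates (R)-pyran F3 from (S)-pyran F4, which is set aside. Sensitised irradiation of F3 then joins the pyran CH=CH to the side-chain trisubstituted alkene. This is the well-known conversion of chromenes bearing a 4-methylpent-3-enyl chain into cyclols, in which the localised diene terminus closes a five-membered ring first; it should give 17 with the same quaternary-carbon control.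

**Step 9 (vinylic substitution by a tertiary alkoxide).** Addition at the hindered, donor-deactivated β-carbon may be slow, leaving room for silyl transfer from the aryl ethers to the alkoxide or reversible attack at the formyl group. The fallback sets out from 10 and returns at 15. Wittig olefination of 10 with isopropylidenetriphenylphosphorane first gives chloro diene F5. Palladium-catalysed C–O cross-coupling of this alkenyl chloride with sodium alkoxide 13 (Pd2(dba)3, a bulky dialkylbiarylphosphine, toluene, at or below 60 °C) then gives 15 directly. Tertiary alkoxides are suitable partners because they have no β-hydrogen on the carbinol carbon.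

**Step 4 (bromination).** Ring-B or double bromination and α-bromination of the ketone may compete with the wanted substitution at C2. The fallback sets out from 1 and returns at 6, placing the halogen before the tricycle is built. Bromination of 1 (Br2, AcOH, rt) goes ortho to methoxy and para to the existing bromine to give dibromo acid F6. Ullmann coupling with 2 under step-1 conditions should react at the bromide ortho to the carboxymethyl group (carboxylate-assisted; the other bromide is ortho to methoxy and deactivated) to give diaryl ether acid F7. Polyphosphoric acid closes F7 to bromo ketone F8, and BBr3 then gives 6.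

Further compounds
F1 | step 11 | 11-(3,7-dimethylocta-2,6-dien-1-ylidene)-2-(3-methylbut-2-en-1-yl)-3,7-bis(triisopropylsilyloxy)dibenzo[b,f]oxepin-10(11H)-one (dienone) | CC(C)=CCc1cc2c(cc1O[Si](C(C)C)(C(C)C)C(C)C)Oc1cc(O[Si](C(C)C)(C(C)C)C(C)C)ccc1C(=O)C2=CC=C(C)CCC=C(C)C
F2 | step 11 | racemic 2H-pyran fused at C10–C11 of the dibenzoxepine (O on C10), with methyl and 4-methylpent-3-enyl on the sp3 carbon | CC(C)=CCc1cc2c(cc1O[Si](C(C)C)(C(C)C)C(C)C)Oc1cc(O[Si](C(C)C)(C(C)C)C(C)C)ccc1C1=C2C=CC(C)(CCC=C(C)C)O1
F3 | step 11 | (R)-enantiomer of F2 | CC(C)=CCc1cc2c(cc1O[Si](C(C)C)(C(C)C)C(C)C)Oc1cc(O[Si](C(C)C)(C(C)C)C(C)C)ccc1C1=C2C=C[C@@](C)(CCC=C(C)C)O1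
F4 | step 11 | (S)-enantiomer of F2 | CC(C)=CCc1cc2c(cc1O[Si](C(C)C)(C(C)C)C(C)C)Oc1cc(O[Si](C(C)C)(C(C)C)C(C)C)ccc1C1=C2C=C[C@](C)(CCC=C(C)C)O1
F5 | step 9 | 10-chloro-11-(2-methylprop-1-en-1-yl)-2-(3-methylbut-2-en-1-yl)-3,7-bis(triisopropylsilyloxy)dibenzo[b,f]oxepine | CC(C)=CCc1cc2c(cc1O[Si](C(C)C)(C(C)C)C(C)C)Oc1cc(O[Si](C(C)C)(C(C)C)C(C)C)ccc1C(Cl)=C2C=C(C)C
F6 | step 4 | 2-(2,5-dibromo-4-methoxyphenyl)acetic acid | COc1cc(Br)c(CC(=O)O)cc1Br
F7 | step 4 | 2-[5-bromo-4-methoxy-2-(3-methoxyphenoxy)phenyl]acetic acid | COc1cc(Oc2cccc(OC)c2)c(CC(=O)O)cc1Br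
F8 | step 4 | 2-bromo-3,7-dimethoxydibenzo[b,f]oxepin-10(11H)-one | COc1cc2Oc3cc(OC)ccc3C(=O)Cc2cc1Br
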